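(The runs were generated by integration with constants of no real substance; the scatter is artificial.)

**Short storage.** Waiting could not keep target in Monday's flask. At 5 °C, with partner at 105% of the charge, target read 68% at 20.0 s but 24% at 120 s. From those readings I took 66.6 s as the sitting half-life, the time in which target already made loses half of itself.

| flask | starting material | coupling partner | temperature | remark | time |
|---|---|---|---|---|---|
| Monday's | 10 mM | 10.5 mM | 5 °C | run made earlier |  |
| Sunday's | 10 mM | 5.2 mM | 5 °C | run made earlier |  |
| delta | 10 mM (fed, over 80 s) | 10.5 mM | 5 °C | all else is in the flask from the start; the feed brings no volume worth counting | 3.0 min |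
| alpha | 10 mM (in portions, 3, over 80 s) | 10.5 mM | 5 °C | first portion at the start, last at 80 s | 3.0 min |
| zeta | 10 mM (fed, over 80 s) | 10.5 mM |  | the addition at −35 °C, then warmed to 5 °C; the feed brings no volume worth counting | 3.0 min |
| epsilon | 10 mM | 10.5 mM (fed, over 80 s) | 5 °C | all else is in the flask from the start; the feed brings no volume worth counting | 3.0 min |

| run | time / s | target / % | starting material / % |
|---|---|---|---|
| Monday's | 10.0 | 62 | 32 |
| Monday's | 12.0 | 64 | 25 |
| Monday's | 20.0 | 68 | 18 |
| Monday's | 30.0 | 61 | 11 |
| Monday's | 50.0 | 54 | 8 |
| Monday's | 80.0 | 39 | 7 |
| Monday's | 120 | 24 | 3 |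
| Sunday's | 10.0 | 40 | 56 |
| Sunday's | 15.0 | 41 | 52 |
| Sunday's | 20.0 | 37 | 52 |
| Sunday's | 30.0 | 35 | 54 |
| Sunday's | 40.0 | 30 | 52 |

(each reading ± 1.5 percentage points)

- the earlier runs do not show what temperature does; that part of a forecast is a guess

**Sunday's neighbour.** Sunday's flask looked nearly the same, but its partner stood at 52.0% of the charge. Its starting material stopped near 52%, so partner was the limiting reagent, and target read 41% at 15.0 s. Target still fell, to 30% at 40.0 s, which reads as a half-life of 55.5 s, close to Monday's. So Sunday's flask read less target than Monday's, 41% against 68%, while the two lost target at about one pace.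

1. the flask with the highest amount of target, in percent of the starting material charged ("all alike" if they lie within 1.5 percentage points) (delta / alpha / zeta / epsilon / all alike)
2. final target, as a percentage of the starting material charged, in delta
3. final target, as a percentage of the starting material charged, in alpha
4. final target, as a percentage of the starting material charged, in zeta
5. final target, as a percentage of the starting material charged, in epsilon

**My count.** Monday's first reading of starting material gave a halving time of about 6.08 s, shorter than the sitting half-life, so I assumed that target in a feed appeared about as the feed went in. On that count delta's average target sat 140 s, or 2.10 half-lives, which gave me an estimate of 23.3%. Alpha's portions and epsilon's fed partner went in at the same mean time as delta's feed, so I gave those flasks that estimate too. For zeta I guessed that −35 °C held back coupling and loss, so I began my count when the addition ended. Its 1.50 half-lives gave me an estimate of 35.3%, more than my estimate for the others.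

**The check.** The forecast named zeta, with delta 24.5%, alpha 25%, zeta 33% and epsilon 23.5%, its delta above mine and its zeta below, reasoning of zeta that “The flask then behaves like a batch”. The flasks gave delta 23.0%, alpha 22.9%, zeta 30.5% and epsilon 21.7%.

    crystals ⇌ leaving ligand, rate k1*(cs1 - [leaving ligand]) while solid is left; crystals form when [leaving ligand] > cs1 (solubility = 2.80 mM, k = 0.310 s⁻¹)
    starting material ⇌ intermediate + leaving ligand, settled at all times (K = 5.70 × 10⁻⁶ M, ΔH = −10.0 kJ mol⁻¹)
    coupling partner + intermediate → target (k = 14000 M⁻¹ s⁻¹, Ea = 21.0 kJ mol⁻¹)
    leaving ligand + target → side product (k = 4.50 M⁻¹ s⁻¹, Ea = 38.0 kJ mol⁻¹)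
    coupling partner ⇌ dormant form (K = 1.00, k = 0.0150 s⁻¹, Ea = 81.0 kJ mol⁻¹, ΔH = −17.0 kJ mol⁻¹)
    (constants at 5 °C)

**Steady loss.** Zeta's 30.5% lay below my 35.3%. Its leaving ligand went from 30.6% to 26.9% of the charge between 1.33 min and 3.00 min, close enough to steady for a roughly pseudo-first-order loss of target. That attack on target and the ligand's low solubility together gave zeta its lead of 8.8 percentage points over epsilon; the lead was 0.51 points without the attack and 2.7 points without the low solubility. For zeta's neighbour, with partner cut to 63.0% of the charge, I counted 22.2% after 1.50 half-lives of 66.6 s, and it gave 19.6%.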